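**Retrosynthetic overview**

1. The target is a trans-(2R,3R)-2-aryl-3-methyl-2,3-dihydro-1,4-benzodioxine: ring A is the 3,4,5-trimethoxyphenyl group on C2, ring B the dioxane (O1, C2, C3, O4, C4a, C8a), ring C the benzo ring with OMe at C5 and the (E)-3-hydroxyprop-1-enyl chain at C7.
2. Last disconnection: the allylic alcohol comes from the ethyl (E)-acrylate by reduction with i-Bu2AlH; rings A and C are bought, and ring B is the only ring formed.
3. Key disconnection: the O1–C8a bond of ring B, with C2 taken back to the ketone level. The precursor is a racemic, acyclic 2-aryloxy-1-arylpropan-1-one with iodine on C8a; in one flask, asymmetric transfer hydrogenation under dynamic kinetic resolution sets C2 and C3, then CuI-catalysed O-arylation closes ring B.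
4. Enabling feature: C3 lies between the C2 carbonyl and the aryloxy oxygen O4, so its hydrogen is acidic and the two enantiomers of the ketone interconvert; C8a is the ring C carbon ortho to C4a–O4, so the new C2 alkoxide reaches it through a six-membered ring.
5. The ketone is cut at O4–C3: Williamson alkylation of ethyl 5-iodoferulate (Wittig product of 5-iodovanillin) with the α-bromoketone of 3,4,5-trimethoxypropiophenone.

Key step: step 4

Remark: 5-iodovanillin, ethyl (triphenylphosphoranylidene)acetate and 1-(3,4,5-trimethoxyphenyl)propan-1-one are taken as catalogue compounds, and the ring B locants of the overview are used for all intermediates.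

**Route**

Step 1
Reactants: 1 5-iodovanillin (4-hydroxy-3-iodo-5-methoxybenzaldehyde); 2 ethyl (triphenylphosphoranylidene)acetate
Product: 3 ethyl (E)-3-(4-hydroxy-3-iodo-5-methoxyphenyl)prop-2-enoate
Conditions: toluene, 100 °C
Reagents that add atoms: none
Why: Wittig olefination with a stabilised ylide should give the E-cinnamate and tolerates the free phenol and the aryl iodide; no stereocentre is formed.

Step 2
Reactants: 4 1-(3,4,5-trimethoxyphenyl)propan-1-one
Product: 5 2-bromo-1-(3,4,5-trimethoxyphenyl)propan-1-one (racemic)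
Conditions: CuBr2 (2.1 equiv), EtOAc/CHCl3 (1:1), reflux
Reagents that add atoms: CuBr2 (copper dibromide), [Cu+2].[Br-].[Br-]
Why: α-Bromination of an aryl alkyl ketone with CuBr2 runs through the copper-bound enol, so bromine should enter at the α-carbon and not on the carbonyl-deactivated ring A; the new stereocentre is racemic, which the key step tolerates by design.

Step 3
Reactants: 3 ethyl (E)-3-(4-hydroxy-3-iodo-5-methoxyphenyl)prop-2-enoate; 5 2-bromo-1-(3,4,5-trimethoxyphenyl)propan-1-one
Product: 6 ethyl (E)-3-[3-iodo-5-methoxy-4-{[1-oxo-1-(3,4,5-trimethoxyphenyl)propan-2-yl]oxy}phenyl]prop-2-enoate (racemic)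
Conditions: K2CO3 (1.5 equiv), DMF, 50 °C
Reagents that add atoms: none
Why: Williamson ether synthesis, in which the phenoxide of 3 displaces bromide from the α-keto carbon of 5 by SN2, a displacement the adjacent carbonyl accelerates; the future C3 is formed racemic on purpose.

Step 4
Reactants: 6 ethyl (E)-3-[3-iodo-5-methoxy-4-{[1-oxo-1-(3,4,5-trimethoxyphenyl)propan-2-yl]oxy}phenyl]prop-2-enoate (racemic)
Product: 8 ethyl (E)-3-[(2R,3R)-5-methoxy-3-methyl-2-(3,4,5-trimethoxyphenyl)-2,3-dihydro-1,4-benzodioxin-7-yl]prop-2-enoate, via threo (1R,2R) iodo alcohol 7 (not isolated)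
Conditions: RuCl[(S,S)-TsDPEN](p-cymene) (2 mol %), HCO2H (1.5 equiv), Et3N (3 equiv), DBU (0.3 equiv), DMF, 40 °C, to full conversion; then in the same flask CuI (10 mol %), 3,4,7,8-tetramethyl-1,10-phenanthroline (20 mol %), Cs2CO3 (3 equiv), toluene, 90 °C, argon
Reagents that add atoms: none
Why: The C3–H of 6 lies between the C2 carbonyl and O4, so under Et3N/DBU it should epimerise through the enolate faster than the Ru–H/N–H catalyst transfers hydride (outer-sphere Noyori–Ikariya transfer hydrogenation under dynamic kinetic resolution, closest precedent the reduction of racemic benzoin to hydrobenzoin), and the whole racemate is drawn through one enantiomer. The (S,S) ligand fixes the carbonyl face and hence 2R, while the non-chelated Felkin–Anh arrangement (aryloxy group anti to the incoming hydride, C3–H on the approach side) makes only the 3R ketone the fast partner, so 7 should form as the threo (1R,2R) alcohol. In the second stage the alkoxide of 7 binds CuI/tetramethylphenanthroline, the C8a–I bond adds oxidatively to this monovalent copper alkoxide and reductive elimination from trivalent copper forms O1–C8a (Ullmann-type intramolecular O-arylation, the known route from 2-(2-halophenoxy)ethanols to 1,4-benzodioxanes). Ring B closes as a six-membered ring by ipso attack of O1 on C8a through a seven-membered copper chelate with both stereocentres untouched, so the threo alcohol maps onto the trans (2R,3R) ring. The step needs carbonyl-over-alkene and carbonyl-over-C–I chemoselectivity in the reduction, which this class of Ru hydride provides, and a single site of arylation, which the lone iodine ortho to O4 secures. Copper is chosen over palladium so that the aryl iodide does not enter Heck coupling with the cinnamate, and the side chain is kept as the ester so that no free primary alcohol competes for the aryl iodide.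

Step 5
Reactants: 8 ethyl (E)-3-[(2R,3R)-5-methoxy-3-methyl-2-(3,4,5-trimethoxyphenyl)-2,3-dihydro-1,4-benzodioxin-7-yl]prop-2-enoate
Product: 9 (E)-3-[(2R,3R)-5-methoxy-3-methyl-2-(3,4,5-trimethoxyphenyl)-2,3-dihydro-1,4-benzodioxin-7-yl]prop-2-en-1-ol
Conditions: i-Bu2AlH (3 equiv), CH2Cl2, −78 to 0 °C; aqueous KNaC4H4O6 work-up
Reagents that add atoms: none
Why: 1,2-Reduction of an α,β-unsaturated ester by i-Bu2AlH at low temperature should give the (E)-allylic alcohol without touching the alkene geometry, the aryl ethers or the two stereocentres of ring B, which no longer carry an acidifying neighbour.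

**Compound list**

1 | 5-iodovanillin (4-hydroxy-3-iodo-5-methoxybenzaldehyde) | COc1cc(C=O)cc(I)c1O | starting material
2 | ethyl (triphenylphosphoranylidene)acetate | CCOC(=O)C=P(c1ccccc1)(c1ccccc1)c1ccccc1 | starting material
3 | ethyl (E)-3-(4-hydroxy-3-iodo-5-methoxyphenyl)prop-2-enoate | CCOC(=O)/C=C/c1cc(I)c(O)c(OC)c1 | intermediate
4 | 1-(3,4,5-trimethoxyphenyl)propan-1-one | CCC(=O)c1cc(OC)c(OC)c(OC)c1 | starting material
5 | 2-bromo-1-(3,4,5-trimethoxyphenyl)propan-1-one (racemic) | CC(Br)C(=O)c1cc(OC)c(OC)c(OC)c1 | intermediate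
6 | ethyl (E)-3-[3-iodo-5-methoxy-4-{[1-oxo-1-(3,4,5-trimethoxyphenyl)propan-2-yl]oxy}phenyl]prop-2-enoate (racemic) | CCOC(=O)/C=C/c1cc(I)c(OC(C)C(=O)c2cc(OC)c(OC)c(OC)c2)c(OC)c1 | intermediate
7 | ethyl (E)-3-[4-{[(1R,2R)-1-hydroxy-1-(3,4,5-trimethoxyphenyl)propan-2-yl]oxy}-3-iodo-5-methoxyphenyl]prop-2-enoate (threo; formed in the flask, not isolated) | COc1cc([C@@H](O)[C@H](Oc2c(I)cc(/C=C/C(=O)OCC)cc2OC)C)cc(OC)c1OC | intermediate
8 | ethyl (E)-3-[(2R,3R)-5-methoxy-3-methyl-2-(3,4,5-trimethoxyphenyl)-2,3-dihydro-1,4-benzodioxin-7-yl]prop-2-enoate | COc1cc([C@H]2Oc3cc(/C=C/C(=O)OCC)cc(OC)c3O[C@@H]2C)cc(OC)c1OC | intermediate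
9 | (E)-3-[(2R,3R)-5-methoxy-3-methyl-2-(3,4,5-trimethoxyphenyl)-2,3-dihydro-1,4-benzodioxin-7-yl]prop-2-en-1-ol | COc1cc([C@H]2Oc3cc(/C=C/CO)cc(OC)c3O[C@@H]2C)cc(OC)c1OC | target

**Step count and risks**

Total step count: 5. Longest linear sequence: 4 steps (steps 1, 3, 4 and 5; step 2 is a one-step branch).

Steps most likely to fail:

Step 4. The funnel may not run cleanly: epimerisation at C3 may lag behind hydride transfer, or hydride may arrive with erythro instead of threo preference. Either fault would lead, after ring closure, to the cis-disubstituted ring B or to lowered enantiomeric purity. The fallback sets out from 6 and comes back at 8. The reduction is run as a separate operation with the mirror-image catalyst RuCl[(R,R)-TsDPEN](p-cymene) in HCO2H/Et3N, and the erythro alcohol ethyl (E)-3-[4-{[(1S,2R)-1-hydroxy-1-(3,4,5-trimethoxyphenyl)propan-2-yl]oxy}-3-iodo-5-methoxyphenyl]prop-2-enoate F1 is isolated and freed from its diastereomer by chromatography. A Mitsunobu reaction with 4-nitrobenzoic acid (PPh3, DIAD, THF, 0 °C) should invert the carbinol centre and give (1R,2R)-2-{4-[(E)-3-ethoxy-3-oxoprop-1-enyl]-2-iodo-6-methoxyphenoxy}-1-(3,4,5-trimethoxyphenyl)propyl 4-nitrobenzoate F2. Ethanolysis (K2CO3, EtOH) releases 7, which is isolated and closed in a separate flask with CuI, 3,4,7,8-tetramethyl-1,10-phenanthroline and Cs2CO3 in toluene to reach 8.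

Step 3. Substitution by the doubly ortho-substituted, acrylate-delocalised phenoxide may be slower than base-induced loss of HBr from 5 or enolate self-condensation. The fallback sets out from 5 and comes back at 6. Compound 5 is converted with HCO2Na in aqueous ethanol at reflux into 2-hydroxy-1-(3,4,5-trimethoxyphenyl)propan-1-one F3, and this is coupled with phenol 3 under Mitsunobu conditions (PPh3, DIAD, THF, 0 °C to room temperature), where the alcohol is the activated partner and no base is present; this should give 6.

Step 2. Electrophilic bromine may attack the electron-rich ring A or a second α-hydrogen. The fallback sets out from 4 and comes back at 6. α-Sulfonyloxylation of 4 with PhI(OH)OTs in MeCN at reflux should give 1-oxo-1-(3,4,5-trimethoxyphenyl)propan-2-yl 4-methylbenzenesulfonate F4, which replaces 5 as the electrophile in the alkylation of 3 (K2CO3, DMF, 50 °C) and so delivers 6.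

**Further compounds**

F1 | step 4 | ethyl (E)-3-[4-{[(1S,2R)-1-hydroxy-1-(3,4,5-trimethoxyphenyl)propan-2-yl]oxy}-3-iodo-5-methoxyphenyl]prop-2-enoate | COc1cc([C@H](O)[C@H](Oc2c(I)cc(/C=C/C(=O)OCC)cc2OC)C)cc(OC)c1OC
F2 | step 4 | (1R,2R)-2-{4-[(E)-3-ethoxy-3-oxoprop-1-enyl]-2-iodo-6-methoxyphenoxy}-1-(3,4,5-trimethoxyphenyl)propyl 4-nitrobenzoate | COc1cc([C@@H](OC(=O)c3ccc(cc3)[N+](=O)[O-])[C@H](Oc2c(I)cc(/C=C/C(=O)OCC)cc2OC)C)cc(OC)c1OC
F3 | step 3 | 2-hydroxy-1-(3,4,5-trimethoxyphenyl)propan-1-one (racemic) | CC(O)C(=O)c1cc(OC)c(OC)c(OC)c1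
F4 | step 2 | 1-oxo-1-(3,4,5-trimethoxyphenyl)propan-2-yl 4-methylbenzenesulfonate (racemic) | CC(OS(=O)(=O)c1ccc(C)cc1)C(=O)c1cc(OC)c(OC)c(OC)c1
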